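## Structural features

The target is an open-chain 1-O-alkyl-2-O-aroyl glycerol. A twelve-carbon chain is attached through an ether oxygen to glycerol C1, the oxygen on C2 carries the acyl group of 4-hydroxybenzoic acid (a para-disubstituted benzene, the only ring), and C3 is a free primary carbinol. The chain holds a conjugated (4E,6Z,8E)-triene that begins three methylene groups from the ether oxygen and ends in a propyl group. Glycerol C2 is the only stereocentre (S in the target) and has no stereogenic neighbour; its two CH2O arms differ only in what the oxygen carries, so it must be set by an external chiral agent. The fragile elements are the triene (geometric isomerisation by light, acid, radicals or metals; thermal electrocyclisation; autoxidation), the secondary aryl ester beside a free primary hydroxyl (1,2-acyl shift to the primary oxygen), and the phenol. The real difficulty is threefold: making the central cis double bond cleanly between two trans ones, fixing C2 on an almost symmetric glycerol, and freeing the C3 hydroxyl last without letting the aroyl group move. The key step uses the fact that the ether oxygen, glycerol C1 and the oxygenated C2 stand in the 1,2-relationship left when an alcohol opens an oxirane at its CH2 group, with C3 as the halomethyl carbon of an epihalohydrin.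

## Logic of the disconnections

**23 to 22.** The two O–Si bonds (phenol oxygen and primary C3 oxygen) are cut. Both hydroxyls must be masked while the ester is made, and one fluoride treatment removes both. The demand on the forward step is that the primary hydroxyl be released without an alkoxide that could pull the aroyl group from O2 to O3.

**22 to 18 and 21.** The acyl C–O bond at the secondary oxygen is cut. This separates the achiral aromatic acid from the chiral lipid and leaves a plain esterification. The forward step must acylate a secondary hydroxyl flanked by a silyl ether without silyl migration and without touching the C2–O bond.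

**21 to 19.** The aryl O–Si bond is cut, leading to a commodity acid. The forward step must silylate the phenol and leave the carboxyl free, which is achieved by persilylation and selective hydrolysis of the silyl ester.

**18 to 17 to 16 to 15.** In turn the primary O–Si bond, the C3–OH bond (water adding to an oxirane CH2) and the oxirane C3–O bond (closing on a C–Br carbon) are cut. The reason is that bromine at C3 of 15 must become the free carbinol, and passage through 16 does this with C2 never being a reaction site. Each forward step must react only at C3: displacement at CH2Br, then terminal opening by water.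

**15 to 12 and 13 (key).** The ether O–CH2 bond is cut. This is the only bond between the lipid chain and the glycerol unit, and forming it by terminal opening of 13 also decides the C2 configuration. The gain is large: an achiral alcohol and a cheap racemate. The forward step needs a catalyst that accepts one enantiomer of 13, a racemisation channel for the other, and exclusive attack at the unsubstituted carbon.

**12 to 11.** The two C–H bonds at C6 and C7 are cut, so the cis alkene becomes an alkyne. A central triple bond lets the two trans alkenes be introduced as preformed units. The forward step must be a cis semireduction that stops at the alkene and leaves the flanking alkenes alone.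

**11 to 7 and 10.** The C7–C8 bond (sp–sp2) is cut, giving a terminal enyne and an (E)-alkenyl iodide. The forward coupling must retain the alkene geometry and tolerate the free hydroxyl.

**7 to 4 and 5.** The C5–C6 bond (sp2–sp) is cut, together with the C–Si bond that caps the two-carbon unit. The second (E)-alkenyl iodide and a protected acetylene result. The forward step is the same type of coupling, followed in the same flask by C-desilylation.

**4 to 1 and 10 to 8.** The vinylic C–I bond and the adjacent C–H bond are cut in each iodide, leading to two terminal alkynes. The forward step must add H and a metal syn across the alkyne with the metal at the terminal carbon, and exchange it for iodine with retention.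

## Other disconnections considered

Alternative 1: No skeletal bond is cut. C2 would be created by telling apart the two enantiotopic acetoxymethyl arms of the prochiral diacetate A1, 2-({4-[(tert-butyldimethylsilyl)oxy]benzoyl}oxy)propane-1,3-diyl diacetate. In the forward step a lipase hydrolyses one arm through its acyl-enzyme to give the monoacetate A2, (2R)-1-acetoxy-3-hydroxypropan-2-yl 4-[(tert-butyldimethylsilyl)oxy]benzoate.
- In favour: A1 is achiral and quickly made from 21; the stereocentre arises under ambient, neutral conditions; the aroyl group is already on O2; and the triene would enter late. On exposure of the triene this plan is better than the chosen one.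
- Against: A2 has a free primary hydroxyl beside the secondary aroyl ester, the arrangement most prone to acyl shift, so constitution and configuration are both at risk from the moment the stereocentre exists. The ether bond to the chain would then have to be made on that hydroxyl without base. That leaves alkylation with a very reactive electrophile such as the triflate A3, (4E,6Z,8E)-dodeca-4,6,8-trien-1-yl trifluoromethanesulfonate, under hindered-amine buffering, a weak nucleophile meeting an electrophile whose alkene can participate. The remaining acetate would finally need a second selective (enzymatic) cleavage beside the aroyl ester. The sense and level of the enzyme's preference for a 2-aroyl substrate are open.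
- Comparison: structurally the chosen plan makes the O–CH2 bond and the stereocentre in one event, whereas this one separates them and forms the ether under the least favourable conditions. Mechanistically the two are equals: each is catalytic and each can in principle convert all material into one enantiomer. Step economy is about equal.

Alternative 2: Two C–C bonds of the benzene ring are cut (C1–C6 and C2–C3, counting from the carboxyl-bearing carbon). In the forward step the propiolate A4, (2R)-1-[(4E,6Z,8E)-dodeca-4,6,8-trien-1-yloxy]-3-[(triethylsilyl)oxy]propan-2-yl prop-2-ynoate, and the diene A5, (E)-1-methoxy-3-[(trimethylsilyl)oxy]buta-1,3-diene, undergo [4+2] cycloaddition. Elimination of the methoxy group from the primary cycloadduct then aromatises the ring to A6, (2R)-1-[(4E,6Z,8E)-dodeca-4,6,8-trien-1-yloxy]-3-[(triethylsilyl)oxy]propan-2-yl 4-[(trimethylsilyl)oxy]benzoate.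
- In favour: the polarisation of A5 places the oxygen para to the ester; A6 carries exactly two silyl ethers, so the end of the synthesis equals that of the chosen plan; propiolate esters of hindered alcohols form easily.
- Against: it spends a cycloaddition and an aromatisation on a ring that 19 supplies as a commodity. It needs heat in the presence of the E,Z,E triene, which can electrocyclise and can itself act as a diene toward the electron-poor alkyne. The elimination usually needs acid, which endangers the triethylsilyl ether and, after its loss, the position of the ester. It also leaves both real problems (C2 and the triene geometry) untouched, so a complete synthesis of a silyl analogue of 18 must still precede it.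
- Comparison: structurally it builds the easiest part of the molecule. Mechanistically a concerted pericyclic step is as predictable in regiochemistry as the acyl transfer of step 11, but far less compatible with the triene. Step count is equal at best (propiolate esterification plus cycloaddition against steps 10 and 11).

Alternative 3: The C3–C4 bond of the dodecatrienyl chain is cut. In the forward step the Grignard reagent A8, (3-{[(4R)-2,2-dimethyl-1,3-dioxolan-4-yl]methoxy}propyl)magnesium bromide, adds to an alpha carbon of pyrylium tetrafluoroborate A7. The 2H-pyran A9 so formed opens by a six-electron electrocyclic reaction to the dienal A10, (2Z,4E)-8-{[(4R)-2,2-dimethyl-1,3-dioxolan-4-yl]methoxy}octa-2,4-dienal. An E-selective olefination of A10 with the sulfone A11, 5-(butane-1-sulfonyl)-1-phenyl-1H-tetrazole, would complete the triene, and acetal hydrolysis would join the chosen route at 17.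
- In favour: two of the three double bonds, including the cis one, come from one step without palladium or alkyne reduction. The stereocentre of A8 comes from the chiral pool, so its configuration is certain, and here this plan is better than the chosen one. About five steps to 17 against eight, so it is also better in step count.
- Against: (2Z,4E)-dienals slip easily into the (2E,4E) form under base, acid, light or on silica, and the bond at risk is the central cis bond of the target. The olefination that must create the 8E bond runs under strongly basic conditions on this aldehyde, and sulfone olefinations of conjugated aldehydes are often only moderately E-selective. A geometric mixture of trienes would be very hard to separate. A7 is moisture-sensitive and must be prepared.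
- Comparison: structurally this plan trades a catalytic setting of C2 for a purchased one and is shorter. Mechanistically its electrocyclic opening is elegant, but the geometry of two double bonds then rests on kinetic control that later steps can erode. In the chosen plan the 4E and 8E bonds are fixed by syn hydrometalation and the 6Z bond by syn reduction of an alkyne. The chosen plan accepts more steps for a triene of secure geometry.

Key step: step 6

**Remarks on the chemistry and assumptions**

- (salen) denotes N,N'-bis(3,5-di-tert-butylsalicylidene)cyclohexane-1,2-diaminate. In the linked catalyst of step 6 the 5-tert-butyl groups are replaced by diester tethers that join neighbouring (salen)Co(OTs) units into macrocyclic oligomers. The linked form is chosen because an aliphatic alcohol is a much poorer partner than a phenol for a single (salen)Co centre.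
- Assumption: the (R,R) ligand selects the (R) enantiomer of 13, as it does for epihalohydrins and glycidyl ethers in hydrolytic resolution. The (S,S) ligand is therefore the matched one for hydrolysing (S)-16 in step 8.
- The configuration at glycerol C2 is set in step 6 and never touched afterwards. The change of descriptor along 15 (R), 16 (S), 17 (S), 18 (R), 22 (R), 23 (S) reflects substituent priorities only.
- The key-step precursor 12 and product 15 are mutually consistent in constitution, alkene geometry and configuration and are used unchanged. The design choices around them are the linked catalyst, an excess of cheap 13, a second zirconium hydride equivalent for the free hydroxyl in step 1, and the C-desilylation merged into step 2.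
- In step 6 the net reaction is the addition of 12 to 13 with every atom retained. The bromide of LiBr and a hydroxyl proton are only borrowed to make 14 and are handed back as LiBr when 14 recloses to 13.
- In the line notations the two cyclopentadienyl ligands on zirconium are written as separate cyclopentadienide rings.
- From 12 onward all operations are run under argon, in the dark, at or below room temperature, with a trace of BHT in stored solutions.

## Route

Step 1
Reactants: 1 pent-4-yn-1-ol
Product: 4 (4E)-5-iodopent-4-en-1-ol, via chloridozirconocene pent-4-yn-1-olate 2 (not isolated), via O-zirconated (E)-alkenylzirconocene chloride 3 (not isolated)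
Conditions: Cp2Zr(H)Cl (2.3 equiv), THF, 0 °C → rt, dark; then I2 (1.3 equiv), THF, −20 → 0 °C; aq. Na2S2O3/NaHCO3
Reagents that add atoms: iodine, II
Why: The first hydride equivalent converts the hydroxyl into a zirconium alkoxide with loss of H2; the second adds syn across the terminal alkyne with zirconium at the terminal carbon (hydrozirconation), and iodinolysis of the C–Zr bond with retention gives the E iodide.

Step 2
Reactants: 4 (4E)-5-iodopent-4-en-1-ol; 5 ethynyltrimethylsilane (1.3 equiv)
Product: 7 (4E)-hept-4-en-6-yn-1-ol, via (4E)-7-(trimethylsilyl)hept-4-en-6-yn-1-ol 6 (not isolated)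
Conditions: Pd(PPh3)2Cl2 (2 mol%), CuI (4 mol%), Et3N (3 equiv), THF, rt, Ar; after full consumption of 4: MeOH, K2CO3 (0.3 equiv), rt, same flask
Reagents that add atoms: none
Why: Sonogashira coupling of an (E)-alkenyl iodide runs at room temperature with retention of geometry and tolerates the free hydroxyl; base-catalysed methanolysis then cleaves only the C(sp)–Si bond.

Step 3
Reactants: 8 pent-1-yne
Product: 10 (1E)-1-iodopent-1-ene, via (1E)-pent-1-en-1-ylzirconocene chloride 9 (not isolated)
Conditions: Cp2Zr(H)Cl (1.1 equiv), CH2Cl2, rt, dark; then I2 (1.05 equiv), 0 °C; product kept as a concentrated solution (volatile)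
Reagents that add atoms: iodine, II
Why: Hydrozirconation–iodination: syn addition of Zr–H with the metal at the terminal carbon, then iodinolysis with retention, fixes the E geometry.

Step 4
Reactants: 7 (4E)-hept-4-en-6-yn-1-ol; 10 (1E)-1-iodopent-1-ene (1.2 equiv)
Product: 11 (4E,8E)-dodeca-4,8-dien-6-yn-1-ol
Conditions: Pd(PPh3)4 (3 mol%), CuI (6 mol%), Et3N (3 equiv), THF, rt, Ar, dark
Reagents that add atoms: none
Why: A second Sonogashira coupling joins the terminal enyne to the alkenyl iodide with both alkene geometries retained, giving the conjugated dienyne used for E,Z,E trienes.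

Step 5
Reactants: 11 (4E,8E)-dodeca-4,8-dien-6-yn-1-ol
Product: 12 (4E,6Z,8E)-dodeca-4,6,8-trien-1-ol
Conditions: Zn(Cu/Ag) [Zn dust activated with Cu(OAc)2·H2O, then AgNO3], MeOH–H2O 1:1, rt → 35 °C, Ar, dark; used at once in step 6
Reagents that add atoms: none
Why: Boland reduction: the activated zinc surface delivers two hydrogens syn to a conjugated alkyne and does not reduce the resulting triene or the flanking alkenes, so the new 6,7 double bond is Z.

Step 6
Reactants: 12 (4E,6Z,8E)-dodeca-4,6,8-trien-1-ol; 13 racemic epibromohydrin (2.0 equiv)
Product: 15 (2R)-1-bromo-3-[(4E,6Z,8E)-dodeca-4,6,8-trien-1-yloxy]propan-2-ol, via 1,3-dibromopropan-2-ol 14 (not isolated)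
Conditions: linked oligomeric (R,R)-(salen)Co(OTs) (3 mol% Co), LiBr (5 mol%), 3 Å MS, MeCN, 4 °C, Ar, dark; excess 13 and residual 14 stripped in vacuo
Reagents that add atoms: none
Why: Proposed new method: the alkoxide of 12 held on one trivalent cobalt centre of the linked (salen)Co framework attacks the CH2 terminus of an oxirane that a second cobalt centre activates as a Lewis acid, so the O–CH2 bond forms by a bimetallic SN2 opening and the C2–O bond is never broken. The closest known reactions are the (salen)Co-catalysed dynamic opening of epibromohydrin by phenols and by water, and the kinetic-resolution alcoholysis of terminal epoxides by primary alcohols with linked (salen)Co sulfonates; only their combination is new. No ring is closed. The stereocentre of 15 is selected and not created at carbon: the (R,R) ligand pocket should admit (R)-13 far faster than (S)-13, and because attack is at the oxirane CH2 its configuration passes unchanged into the (R)-carbinol. Bromide from LiBr (and the Co–Br formed from it), with a hydroxyl proton of the medium as the acid, opens either enantiomer of 13 at its CH2 to achiral 14, which recloses to both enantiomers and hands that bromide back as LiBr, so the unreactive enantiomer is fed continuously into the reactive one and all atoms of 12 and 13 end up in 15. Two selectivities are needed: discrimination between the equilibrating enantiomers, secured by the ligand and backed by the excess of cheap 13, and attack at the terminal carbon, secured by the unhindered CH2 and the bromomethyl group that deactivates C2. The near-neutral medium, low temperature and exclusion of light should leave the E,Z,E triene untouched.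

Step 7
Reactants: 15 (2R)-1-bromo-3-[(4E,6Z,8E)-dodeca-4,6,8-trien-1-yloxy]propan-2-ol
Product: 16 (2S)-2-{[(4E,6Z,8E)-dodeca-4,6,8-trien-1-yloxy]methyl}oxirane
Conditions: K2CO3 (1.5 equiv), MeOH, 0 °C → rt, dark
Reagents that add atoms: none
Why: Intramolecular Williamson reaction (3-exo-tet): the secondary alkoxide displaces bromide at the neighbouring CH2, so the stereocentre keeps its C–O bond and its spatial arrangement.

Step 8
Reactants: 16 (2S)-2-{[(4E,6Z,8E)-dodeca-4,6,8-trien-1-yloxy]methyl}oxirane
Product: 17 (2S)-3-[(4E,6Z,8E)-dodeca-4,6,8-trien-1-yloxy]propane-1,2-diol
Conditions: (S,S)-(salen)Co(OAc) (1 mol%), H2O (1.05 equiv), THF, 0 °C → rt, dark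
Reagents that add atoms: water, O
Why: Cobalt-catalysed hydrolytic opening of a glycidyl ether in the matched pairing: hydroxide on one cobalt attacks the terminal CH2 of the epoxide bound to another, so C2 is retained, the medium stays neutral, and any minor enantiomer of 16 reacts slowly and is left behind.

Step 9
Reactants: 17 (2S)-3-[(4E,6Z,8E)-dodeca-4,6,8-trien-1-yloxy]propane-1,2-diol
Product: 18 (2R)-1-[(tert-butyldimethylsilyl)oxy]-3-[(4E,6Z,8E)-dodeca-4,6,8-trien-1-yloxy]propan-2-ol
Conditions: TBSCl (1.05 equiv), imidazole (2.0 equiv), CH2Cl2, −20 → 0 °C
Reagents that add atoms: tert-butyldimethylsilyl chloride, CC(C)(C)[Si](C)(C)Cl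
Why: Selective silylation: the bulky silyl chloride reacts with the primary hydroxyl of a 1,2-diol much faster than with the secondary one.

Step 10
Reactants: 19 4-hydroxybenzoic acid
Product: 21 4-[(tert-butyldimethylsilyl)oxy]benzoic acid, via tert-butyldimethylsilyl 4-[(tert-butyldimethylsilyl)oxy]benzoate 20 (not isolated)
Conditions: TBSCl (2.3 equiv), imidazole (5 equiv), DMF, rt; then AcOH–THF–H2O 3:1:1, rt
Reagents that add atoms: tert-butyldimethylsilyl chloride, CC(C)(C)[Si](C)(C)Cl
Why: Persilylation followed by selective hydrolysis: the silyl ester is far more labile to mild aqueous acid than the aryl silyl ether, so only the carboxyl is released.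

Step 11
Reactants: 18 (2R)-1-[(tert-butyldimethylsilyl)oxy]-3-[(4E,6Z,8E)-dodeca-4,6,8-trien-1-yloxy]propan-2-ol; 21 4-[(tert-butyldimethylsilyl)oxy]benzoic acid (1.2 equiv)
Product: 22 (2R)-1-[(tert-butyldimethylsilyl)oxy]-3-[(4E,6Z,8E)-dodeca-4,6,8-trien-1-yloxy]propan-2-yl 4-[(tert-butyldimethylsilyl)oxy]benzoate
Conditions: DCC (1.3 equiv), DMAP (0.2 equiv), CH2Cl2, 0 °C → rt, dark
Reagents that add atoms: none
Why: Steglich esterification: the acylpyridinium from the O-acylisourea acylates the secondary hydroxyl at its O–H bond, so C2 is retained, and the neutral conditions leave both silyl ethers and the triene alone.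

Step 12
Reactants: 22 (2R)-1-[(tert-butyldimethylsilyl)oxy]-3-[(4E,6Z,8E)-dodeca-4,6,8-trien-1-yloxy]propan-2-yl 4-[(tert-butyldimethylsilyl)oxy]benzoate
Product: 23 (2S)-1-[(4E,6Z,8E)-dodeca-4,6,8-trien-1-yloxy]-3-hydroxypropan-2-yl 4-hydroxybenzoate
Conditions: TBAF (2.4 equiv) premixed with AcOH (2.6 equiv), THF, 0 °C → rt, dark; pH 6 phosphate work-up; fast chromatography on boric-acid-treated silica
Reagents that add atoms: none
Why: Fluoride-induced cleavage of both O–Si bonds (aryl fast, primary alkyl slower); acetic acid protonates the phenoxide and alkoxide as they form, which is what suppresses the base-driven 2-to-3 acyl shift.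

## Compound list

1 | pent-4-yn-1-ol | C#CCCCO | starting material
2 | chloridobis(cyclopentadienyl)(pent-4-yn-1-olato)zirconium | C#CCCCO[Zr+2]Cl.c1cc[cH-]c1.c1cc[cH-]c1 | intermediate
3 | chloridobis(cyclopentadienyl)zirconium (4E)-5-[chloridobis(cyclopentadienyl)zirconio]pent-4-en-1-olate | Cl[Zr+2]OCCC/C=C/[Zr+2]Cl.c1cc[cH-]c1.c1cc[cH-]c1.c1cc[cH-]c1.c1cc[cH-]c1 | intermediate
4 | (4E)-5-iodopent-4-en-1-ol | OCCC/C=C/I | intermediate
5 | ethynyltrimethylsilane | C#C[Si](C)(C)C | starting material
6 | (4E)-7-(trimethylsilyl)hept-4-en-6-yn-1-ol | C[Si](C)(C)C#C/C=C/CCCO | intermediate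
7 | (4E)-hept-4-en-6-yn-1-ol | C#C/C=C/CCCO | intermediate
8 | pent-1-yne | CCCC#C | starting material
9 | chloridobis(cyclopentadienyl)[(1E)-pent-1-en-1-yl]zirconium | CCC/C=C/[Zr+2]Cl.c1cc[cH-]c1.c1cc[cH-]c1 | intermediate
10 | (1E)-1-iodopent-1-ene | CCC/C=C/I | intermediate
11 | (4E,8E)-dodeca-4,8-dien-6-yn-1-ol | CCC/C=C/C#C/C=C/CCCO | intermediate
12 | (4E,6Z,8E)-dodeca-4,6,8-trien-1-ol | CCC/C=C/C=C\C=C\CCCO | intermediate
13 | racemic epibromohydrin, 2-(bromomethyl)oxirane | BrCC1CO1 | starting material
14 | 1,3-dibromopropan-2-ol | OC(CBr)CBr | intermediate
15 | (2R)-1-bromo-3-[(4E,6Z,8E)-dodeca-4,6,8-trien-1-yloxy]propan-2-ol | CCC/C=C/C=C\C=C\CCCOC[C@H](CBr)O | intermediate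
16 | (2S)-2-{[(4E,6Z,8E)-dodeca-4,6,8-trien-1-yloxy]methyl}oxirane | CCC/C=C/C=C\C=C\CCCOC[C@@H]1CO1 | intermediate
17 | (2S)-3-[(4E,6Z,8E)-dodeca-4,6,8-trien-1-yloxy]propane-1,2-diol | CCC/C=C/C=C\C=C\CCCOC[C@H](CO)O | intermediate
18 | (2R)-1-[(tert-butyldimethylsilyl)oxy]-3-[(4E,6Z,8E)-dodeca-4,6,8-trien-1-yloxy]propan-2-ol | CCC/C=C/C=C\C=C\CCCOC[C@H](CO[Si](C)(C)C(C)(C)C)O | intermediate
19 | 4-hydroxybenzoic acid | OC(=O)c1ccc(O)cc1 | starting material
20 | tert-butyldimethylsilyl 4-[(tert-butyldimethylsilyl)oxy]benzoate | CC(C)(C)[Si](C)(C)OC(=O)c1ccc(O[Si](C)(C)C(C)(C)C)cc1 | intermediate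
21 | 4-[(tert-butyldimethylsilyl)oxy]benzoic acid | OC(=O)c1ccc(O[Si](C)(C)C(C)(C)C)cc1 | intermediate
22 | (2R)-1-[(tert-butyldimethylsilyl)oxy]-3-[(4E,6Z,8E)-dodeca-4,6,8-trien-1-yloxy]propan-2-yl 4-[(tert-butyldimethylsilyl)oxy]benzoate | CCC/C=C/C=C\C=C\CCCOC[C@H](CO[Si](C)(C)C(C)(C)C)OC(=O)c1ccc(O[Si](C)(C)C(C)(C)C)cc1 | intermediate
23 | (2S)-1-[(4E,6Z,8E)-dodeca-4,6,8-trien-1-yloxy]-3-hydroxypropan-2-yl 4-hydroxybenzoate | CCC/C=C/C=C\C=C\CCCOC[C@H](CO)OC(=O)c1ccc(O)cc1 | target

## Step count and risk

Total: 12 steps. Longest linear sequence: 10 steps (1, 2, 4, 5, 6, 7, 8, 9, 11, 12); steps 3 and 10 are side branches.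

**Step 6 (key step, proposed new method).** The most likely failure is slow turnover of the aliphatic alcohol at cobalt, because an alkanol is much less acidic than the phenols for which the dynamic opening is established. Bromide would then park 13 as 14 and the alcohol would remain. A second risk is erosion of enantiomeric purity late in the reaction if racemisation of 13 lags behind consumption of its reactive enantiomer; the excess of 13 is there to counter this. The fallback uses only known chemistry and takes the stereocentre from the chiral pool. It sets out from 12, which is converted with methanesulfonyl chloride and triethylamine into (4E,6Z,8E)-dodeca-4,6,8-trien-1-yl methanesulfonate F1. F1 alkylates the sodium alkoxide of commercial (R)-solketal (NaH, THF–DMF) to give (4R)-4-{[(4E,6Z,8E)-dodeca-4,6,8-trien-1-yloxy]methyl}-2,2-dimethyl-1,3-dioxolane F2. Aqueous acetic acid at room temperature removes the acetonide, and the route is rejoined at 17, bypassing 15 and 16.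

**Step 12.** The likely failure is migration of the aroyl group from O2 to the freshly released primary oxygen, during the fluoride treatment or on silica. Cleavage of the primary silyl ether is the slow part, and the longer it takes the longer the product sits in a medium where alkoxide can form. The fallback unveils the primary hydroxyl enzymatically at neutral pH and sets out from 17. Immobilised Candida antarctica lipase B and vinyl acetate acetylate the primary hydroxyl to give (2R)-3-[(4E,6Z,8E)-dodeca-4,6,8-trien-1-yloxy]-2-hydroxypropyl acetate F3. Esterification with 21 (DCC, DMAP) gives (2R)-1-(acetyloxy)-3-[(4E,6Z,8E)-dodeca-4,6,8-trien-1-yloxy]propan-2-yl 4-[(tert-butyldimethylsilyl)oxy]benzoate F4. Brief buffered fluoride treatment removes the aryl silyl group while O3 is still acetylated, giving (2R)-1-(acetyloxy)-3-[(4E,6Z,8E)-dodeca-4,6,8-trien-1-yloxy]propan-2-yl 4-hydroxybenzoate F5. The same lipase with ethanol in tert-butyl methyl ether then removes the primary acetate, the way 2-acylglycerols are made from triglycerides, and the route ends at 23.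

**Step 5.** The likely failures are incomplete reduction, leaving dienyne that is hard to separate from the triene, or partial geometric isomerisation or over-reduction on a too-active zinc surface or under light. The fallback installs the cis bond before the triene is assembled and sets out from 7. N-iodosuccinimide with catalytic AgNO3 gives (4E)-7-iodohept-4-en-6-yn-1-ol F6. Diimide generated from 2-nitrobenzenesulfonylhydrazide and triethylamine reduces the iodoalkyne syn to (4E,6Z)-7-iodohepta-4,6-dien-1-ol F7. Suzuki–Miyaura coupling of F7 with commercial (1E)-pent-1-en-1-ylboronic acid (Pd(PPh3)4, aqueous KOH, THF, room temperature) proceeds with retention at both partners and rejoins the route at 12.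

**Step 1.** The likely failure is incomplete hydrozirconation. The zirconium alkoxide formed first may be poorly soluble and may consume hydride unevenly, and adventitious protonolysis of the alkenyl–zirconium bond would give the simple alkene in place of the iodide. The fallback protects first and sets out from 1. Silylation (TBSCl, imidazole) gives tert-butyldimethyl(pent-4-yn-1-yloxy)silane F8. Hydrozirconation with one equivalent of Cp2Zr(H)Cl and iodination give tert-butyl{[(4E)-5-iodopent-4-en-1-yl]oxy}dimethylsilane F9. Sonogashira coupling with 5 gives tert-butyldimethyl{[(4E)-7-(trimethylsilyl)hept-4-en-6-yn-1-yl]oxy}silane F10. TBAF added to the same flask removes both silicon groups and the route is rejoined at 7.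

## Further compounds

F1 | step 6 | (4E,6Z,8E)-dodeca-4,6,8-trien-1-yl methanesulfonate | CCC/C=C/C=C\C=C\CCCOS(C)(=O)=O
F2 | step 6 | (4R)-4-{[(4E,6Z,8E)-dodeca-4,6,8-trien-1-yloxy]methyl}-2,2-dimethyl-1,3-dioxolane | CCC/C=C/C=C\C=C\CCCOC[C@@H]1COC(C)(C)O1
F3 | step 12 | (2R)-3-[(4E,6Z,8E)-dodeca-4,6,8-trien-1-yloxy]-2-hydroxypropyl acetate | CCC/C=C/C=C\C=C\CCCOC[C@H](COC(C)=O)O
F4 | step 12 | (2R)-1-(acetyloxy)-3-[(4E,6Z,8E)-dodeca-4,6,8-trien-1-yloxy]propan-2-yl 4-[(tert-butyldimethylsilyl)oxy]benzoate | CCC/C=C/C=C\C=C\CCCOC[C@H](COC(C)=O)OC(=O)c1ccc(O[Si](C)(C)C(C)(C)C)cc1
F5 | step 12 | (2R)-1-(acetyloxy)-3-[(4E,6Z,8E)-dodeca-4,6,8-trien-1-yloxy]propan-2-yl 4-hydroxybenzoate | CCC/C=C/C=C\C=C\CCCOC[C@H](COC(C)=O)OC(=O)c1ccc(O)cc1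
F6 | step 5 | (4E)-7-iodohept-4-en-6-yn-1-ol | OCCC/C=C/C#CI
F7 | step 5 | (4E,6Z)-7-iodohepta-4,6-dien-1-ol | OCCC/C=C/C=C\I
F8 | step 1 | tert-butyldimethyl(pent-4-yn-1-yloxy)silane | C#CCCCO[Si](C)(C)C(C)(C)C
F9 | step 1 | tert-butyl{[(4E)-5-iodopent-4-en-1-yl]oxy}dimethylsilane | I/C=C/CCCO[Si](C)(C)C(C)(C)C
F10 | step 1 | tert-butyldimethyl{[(4E)-7-(trimethylsilyl)hept-4-en-6-yn-1-yl]oxy}silane | C[Si](C)(C)C#C/C=C/CCCO[Si](C)(C)C(C)(C)C
A1 | alternative 1 | 2-({4-[(tert-butyldimethylsilyl)oxy]benzoyl}oxy)propane-1,3-diyl diacetate | CC(=O)OCC(COC(C)=O)OC(=O)c1ccc(O[Si](C)(C)C(C)(C)C)cc1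
A2 | alternative 1 | (2R)-1-acetoxy-3-hydroxypropan-2-yl 4-[(tert-butyldimethylsilyl)oxy]benzoate | OC[C@H](COC(C)=O)OC(=O)c1ccc(O[Si](C)(C)C(C)(C)C)cc1
A3 | alternative 1 | (4E,6Z,8E)-dodeca-4,6,8-trien-1-yl trifluoromethanesulfonate | CCC/C=C/C=C\C=C\CCCOS(=O)(=O)C(F)(F)F
A4 | alternative 2 | (2R)-1-[(4E,6Z,8E)-dodeca-4,6,8-trien-1-yloxy]-3-[(triethylsilyl)oxy]propan-2-yl prop-2-ynoate | CCC/C=C/C=C\C=C\CCCOC[C@H](CO[Si](CC)(CC)CC)OC(=O)C#C
A5 | alternative 2 | (E)-1-methoxy-3-[(trimethylsilyl)oxy]buta-1,3-diene | CO/C=C/C(=C)O[Si](C)(C)C
A6 | alternative 2 | (2R)-1-[(4E,6Z,8E)-dodeca-4,6,8-trien-1-yloxy]-3-[(triethylsilyl)oxy]propan-2-yl 4-[(trimethylsilyl)oxy]benzoate | CCC/C=C/C=C\C=C\CCCOC[C@H](CO[Si](CC)(CC)CC)OC(=O)c1ccc(O[Si](C)(C)C)cc1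
A7 | alternative 3 | pyrylium tetrafluoroborate | c1cc[o+]cc1.F[B-](F)(F)F
A8 | alternative 3 | (3-{[(4R)-2,2-dimethyl-1,3-dioxolan-4-yl]methoxy}propyl)magnesium bromide | Br[Mg]CCCOC[C@@H]1COC(C)(C)O1
A9 | alternative 3 | 2-(3-{[(4R)-2,2-dimethyl-1,3-dioxolan-4-yl]methoxy}propyl)-2H-pyran | CC1(C)OC[C@@H](COCCCC2C=CC=CO2)O1
A10 | alternative 3 | (2Z,4E)-8-{[(4R)-2,2-dimethyl-1,3-dioxolan-4-yl]methoxy}octa-2,4-dienal | O=C/C=C\C=C\CCCOC[C@@H]1COC(C)(C)O1
A11 | alternative 3 | 5-(butane-1-sulfonyl)-1-phenyl-1H-tetrazole | CCCCS(=O)(=O)c1nnnn1-c1ccccc1
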